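The solid reagent is a budget: what a flask has spent plus what it still holds stays equal to its charge.

| flask | substrate | solid reagent | remark | time |
|---|---|---|---|---|
| gamma | 0.080 M | 0.060 M | run made earlier |  |
| epsilon | 0.080 M | 0.090 M | run made earlier |  |
| flask | 0.080 M | 0.120 M |  | 6.0 min |

- gamma (time / min: double product / %, first product / %): 1.50: 3, 18; 2.00: 2, 21; 2.50: 5, 21; 4.00: 6, 22
- epsilon (time / min: double product / %, first product / %): 1.50: 2, 19; 2.00: 5, 22; 2.50: 8, 24; 4.00: 18, 25

(each reading ± 1.5 percentage points)

1. time, not beyond 6.0 min, at which the flask holds most double product
2. the amount of double product, in percent of the substrate charged, at that time

- as a solid, counted per litre of solution: solid reagent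
- the numbers in the tables scatter by 1.5 percentage points (one standard deviation)
- at the start none of the solid reagent is in solution

The gamma and epsilon runs differ in solid reagent. At 1.50 min their double product differs by 1 percentage point, against a scatter of 1.5 points, but at 4.00 min gamma reads 6 % and epsilon 18 %. So I read more solid as a longer run on one curve, not a faster one. In epsilon the first product barely moves after 2.50 min, so I draw double product as a straight line from its last two readings:

rate = 6.67 %/min

at 6.0 min: 31.3 %

With first product flat, each new double product also takes a first step, so at one equivalent per step that line costs up to 26.7 % of the substrate charge in reagent after 4.00 min. The flask holds 37.5 % beyond the whole epsilon charge, which is more than that, so I let the line run to the time limit.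

The weak link is the slope, taken over a short span. From 2.00 min to 4.00 min I get 6.50 %/min, the late rate, the percent of double product gained per minute while solid remains. I commit to 6.0 min and 31.0 %.

The forecast gives 5.2 min and 26 %: the product “then stays flat, since no reagent remains”.

The flask gives 30.0 % at 6.00 min.

    substrate + partner → first product + released group (k = 0.690 /M/s)
    substrate + partner → other mono adduct + released group (k = 1.20 /M/s)
    partner + first product → double product + released group (k = 0.290 /M/s)
    partner + other mono adduct → double product + released group (k = 0.230 /M/s)
    solid reagent ⇌ partner, rate k5*(cs5 - [partner]) while solid is left; crystals form when [partner] > cs5 (solubility = 6.20 mM, k = 0.410 /s)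

At 3.00 min the flask has lost 0.0805 M of its solid, and the late rate, counted back from epsilon's last reading, puts double product there at 11.5 %. A neighbouring flask is charged with 0.072 M, less than that loss, so the same reckoning stops it earlier and lower on the line. In that neighbouring flask the solid reagent is the limiting reagent, standing at 0 % at 6.00 min, with 20 % of the substrate left and double product at 9.97 %, below the line's value.

All runs stem from a simulated flask with constants of no real substance, noise included.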